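## Retrosynthetic overview

1. Ring B (the lactone) is closed last by C3–O bond formation: enantioselective oxidative lactonisation of the benzylic C–H bond of the free 6-alkylresorcylic acid, with no carbonyl addition or ketone reduction at C3.
2. The side-chain ketone is unmasked just before that from an internal alkyne by hydroxyl-directed 5-endo-dig hydration. The alkyne serves as a protecting-group-free ketone surrogate, and the carbinol carbon comes from a chiral-pool alkynol.
3. Ring A is built, not bought: polyketide-type C2→C7 aldol aromatisation of a 6-(2-oxoalkyl)-4-methoxy-2-pyranone (an enol-ether-masked triketo acid). This places OMe ortho and OH para to CO2H without any phenol differentiation.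
4. The keto-pyranone comes from C-acylation of lithiated 4-methoxy-6-methyl-2-pyranone with a C16 hydroxy-alkynoic acid, itself made from an alkynol dianion and 11-bromoundecanoic acid.
5. Ring order: ring A (step 3), then ring B (step 5).

Assumption: nature is taken to form ring A by C2–C7 aldol aromatisation of the polyketide and ring B by late benzylic C–H oxygenation of the free resorcylic acid followed by lactonisation; (S)-pent-4-yn-2-ol is taken as a catalogue compound.

## Route

Step 1
Reactants: 1 (S)-pent-4-yn-2-ol; 2 11-bromoundecanoic acid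
Product: 3 (S)-15-hydroxyhexadec-12-ynoic acid
Conditions: 1 (1.15 equiv), n-BuLi (2.3 equiv), THF/DMPU (5:1), −78 → 0 °C; add 2 pre-treated with n-BuLi (1.0 equiv, THF, −78 °C); 0 °C → rt, 16 h; 1 M HCl
Reagents that add atoms: none
Why: The O,C-dilithio derivative of 1 is C-alkylated by the primary bromide of lithium 11-bromoundecanoate (SN2 acetylide alkylation), and the (S)-carbinol centre of 1 is not touched and is carried unchanged to the target.

Step 2
Reactants: 3 (S)-15-hydroxyhexadec-12-ynoic acid; 4 4-methoxy-6-methyl-2H-pyran-2-one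
Product: 6 6-[(S)-16-hydroxy-2-oxoheptadec-13-yn-1-yl]-4-methoxy-2H-pyran-2-one, via acyl imidazolide 5 (not isolated)
Conditions: 3, CDI (1.05 equiv), THF, rt, 1 h; this solution added to 4 (4.5 equiv)/LiN(SiMe3)2 (4.5 equiv), THF, −78 → −20 °C; AcOH quench
Reagents that add atoms: none
Why: Claisen-type C-acylation of the lithium dienolate of 4 (kinetic deprotonation of the 6-methyl group) by the acyl imidazolide; the excess dienolate absorbs the carbinol O–H, the imidazole N–H and the acidic product C–H, and inverse addition keeps O-acylation by the side-chain alkoxide minor.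

Step 3
Reactants: 6 6-[(S)-16-hydroxy-2-oxoheptadec-13-yn-1-yl]-4-methoxy-2H-pyran-2-one
Product: 8 4-hydroxy-6-[(S)-14-hydroxypentadec-11-yn-1-yl]-2-methoxybenzoic acid, via ring-opened enol-ether diketo acid 7 (not isolated)
Conditions: 2 M aq. KOH (10 equiv), 1,4-dioxane, Ar, 60 °C, 6 h; then 1 M HCl to pH 3, 0 °C
Reagents that add atoms: potassium hydroxide, [K+].[OH-] (the hydroxide oxygen ends in the carboxyl group)
Why: Biogenetic-type pyranone-to-resorcylate isomerisation: hydroxide opens the lactone to the enol-ether-masked 3,5,7-triketo acid 7, whose dienolate closes C2→C7 by intramolecular aldol condensation and dehydrates to ring A, while the carboxylate cannot act as a Claisen acceptor and the surviving enol ether fixes OMe ortho and OH para to CO2H.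

Step 4
Reactants: 8 4-hydroxy-6-[(S)-14-hydroxypentadec-11-yn-1-yl]-2-methoxybenzoic acid
Product: 10 4-hydroxy-6-[(S)-14-hydroxy-11-oxopentadecyl]-2-methoxybenzoic acid, via cyclic enol ether 9 (not isolated)
Conditions: Ph3PAuCl (2 mol %), AgOTf (2 mol %), THF/H2O (10:1), rt, 3 h
Reagents that add atoms: water, O
Why: Gold-catalysed 5-endo-dig cycloisomerisation of the homopropargylic alcohol gives the 2,3-dihydrofuran 9, which is hydrolysed in the same flask, so the ketone lands regiospecifically on the alkyne carbon remote from the carbinol (hydroxyl-directed alkyne hydration) and no stereocentre is touched.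

Step 5
Reactants: 10 4-hydroxy-6-[(S)-14-hydroxy-11-oxopentadecyl]-2-methoxybenzoic acid
Product: 13 (S)-5-hydroxy-3-[(S)-13-hydroxy-10-oxotetradecyl]-7-methoxyisobenzofuran-1(3H)-one, via tris-silylated acid 11 (not isolated), via bis-silylated phthalide 12 (not isolated)
Conditions: N,O-bis(trimethylsilyl)acetamide (BSA, 2.5 equiv), PhCl, 50 °C, 1 h; then Cu(MeCN)4PF6 (10 mol %), 2,2′-isopropylidenebis(4-benzyl-2-oxazoline) (12 mol %, whichever enantiomer leads to the 3S phthalide), N-fluorobenzenesulfonimide (NFSI, 1.5 equiv), PhCl, 0 °C → rt, 24 h; then 0.5 M HCl, THF, 0 °C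
Reagents that add atoms: none
Why: Proposed new method: monovalent copper is oxidised by NFSI to a bisoxazoline-bound divalent copper fluoride and the sulfonimidyl radical, which abstracts the benzylic hydrogen (phenol and carbinol are masked as silyl ethers, the remaining C–H bonds are α to a ketone or unactivated); the secondary benzylic radical is captured at copper, the pendant silyl ester displaces fluoride as Me3SiF to give a six-membered trivalent cupracycle, and C–O reductive elimination closes ring B with the chiral ligand deciding the face, so C3 is set (S) in the bond-forming step (which ligand hand gives (S) is fixed on a model 2-alkylbenzoic acid, both hands being commercial); the closest known chemistry is copper/bisoxazoline radical-relay enantioselective benzylic C–H cyanation and the racemic copper- or peroxydisulfate-mediated oxidative lactonisation of 2-alkylbenzoic acids to phthalides, a Kharasch–Sosnovsky-type C–O coupling made intramolecular.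

## Compound list

1 | (S)-pent-4-yn-2-ol | C#CC[C@H](C)O | starting material
2 | 11-bromoundecanoic acid | OC(=O)CCCCCCCCCCBr | starting material
3 | (S)-15-hydroxyhexadec-12-ynoic acid | OC(=O)CCCCCCCCCCC#CC[C@H](C)O | intermediate
4 | 4-methoxy-6-methyl-2H-pyran-2-one | COC1=CC(=O)OC(C)=C1 | starting material
5 | (S)-15-hydroxy-1-(1H-imidazol-1-yl)hexadec-12-yn-1-one | O=C(CCCCCCCCCCC#CC[C@H](C)O)n1ccnc1 | intermediate (not isolated)
6 | 6-[(S)-16-hydroxy-2-oxoheptadec-13-yn-1-yl]-4-methoxy-2H-pyran-2-one | COC1=CC(=O)OC(CC(=O)CCCCCCCCCCC#CC[C@H](C)O)=C1 | intermediate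
7 | (2E,21S)-21-hydroxy-3-methoxy-5,7-dioxodocos-2-en-18-ynoic acid | OC(=O)/C=C(/OC)CC(=O)CC(=O)CCCCCCCCCCC#CC[C@H](C)O | intermediate (not isolated)
8 | 4-hydroxy-6-[(S)-14-hydroxypentadec-11-yn-1-yl]-2-methoxybenzoic acid | COc1cc(O)cc(CCCCCCCCCCC#CC[C@H](C)O)c1C(=O)O | intermediate
9 | 4-hydroxy-2-methoxy-6-{10-[(S)-5-methyl-4,5-dihydrofuran-2-yl]decyl}benzoic acid | COc1cc(O)cc(CCCCCCCCCCC2=CC[C@H](C)O2)c1C(=O)O | intermediate (not isolated)
10 | 4-hydroxy-6-[(S)-14-hydroxy-11-oxopentadecyl]-2-methoxybenzoic acid | COc1cc(O)cc(CCCCCCCCCCC(=O)CC[C@H](C)O)c1C(=O)O | intermediate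
11 | trimethylsilyl 2-methoxy-6-[(S)-11-oxo-14-(trimethylsilyloxy)pentadecyl]-4-(trimethylsilyloxy)benzoate | COc1cc(O[Si](C)(C)C)cc(CCCCCCCCCCC(=O)CC[C@H](C)O[Si](C)(C)C)c1C(=O)O[Si](C)(C)C | intermediate (not isolated)
12 | (S)-7-methoxy-3-[(S)-10-oxo-13-(trimethylsilyloxy)tetradecyl]-5-(trimethylsilyloxy)isobenzofuran-1(3H)-one | COc1cc(O[Si](C)(C)C)cc2c1C(=O)O[C@H]2CCCCCCCCCC(=O)CC[C@H](C)O[Si](C)(C)C | intermediate (not isolated)
13 | (S)-5-hydroxy-3-[(S)-13-hydroxy-10-oxotetradecyl]-7-methoxyisobenzofuran-1(3H)-one | COc1cc(O)cc2c1C(=O)O[C@H]2CCCCCCCCCC(=O)CC[C@H](C)O | target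

## Summary and fallbacks

Total step count: 5. Longest linear sequence: 5 steps (1/2 → 3 → 6 → 8 → 10 → 13).

Steps most likely to fail:

Step 5 (enantioselective benzylic C–H lactonisation). The risks are poor facial control if the C–O bond forms through a free benzylic cation, and competing hydrogen abstraction elsewhere. The fallback gives up catalyst control of C3 and sets out from 10. The same in-situ silylation gives 11, and the radical-relay lactonisation is run with an achiral ligand (4,4′-di-tert-butyl-2,2′-bipyridine, Cu(MeCN)4PF6, NFSI, PhCl, 40 °C), where ring closure by the pendant silyl ester on the benzylic cation is acceptable. This gives 12 together with its C3 epimer, (R)-7-methoxy-3-[(S)-10-oxo-13-(trimethylsilyloxy)tetradecyl]-5-(trimethylsilyloxy)isobenzofuran-1(3H)-one F1. Acidic desilylation then gives 13 and (R)-5-hydroxy-3-[(S)-13-hydroxy-10-oxotetradecyl]-7-methoxyisobenzofuran-1(3H)-one F2, and the two C3 epimers are separated by preparative chiral-phase SFC. The fallback comes back to the route at 13, at the cost of half the material.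

Step 3 (pyranone-to-resorcylic acid isomerisation). The risks under hydroxide are γ-pyranone formation, retro-Claisen cleavage of the diketone, or decarboxylation of the electron-rich acid on work-up. The fallback sets out from 6 and opens the pyranone with methoxide instead (NaOMe, MeOH, reflux), so that the same aldol aromatisation gives the ester, methyl 4-hydroxy-6-[(S)-14-hydroxypentadec-11-yn-1-yl]-2-methoxybenzoate F3. This di-ortho-substituted ester resists saponification, so it is cleaved by SN2 attack of LiSCH2CH2CH3 (5 equiv, HMPA, rt) on the ester methyl group, which leaves the aryl methyl ether alone. This gives 8, where the fallback comes back to the route.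

Step 2 (C-acylation of the pyranone dienolate with a hydroxyl-bearing acyl donor). The risks are O-acylation or oligo-ester formation through the side-chain alkoxide and sluggish acylation of the stabilised anion. The fallback moves the bond formed from C6–C7 to C8–C9 and sets out from 4 and 1. Lithiated 4 is C-acetylated with N-acetylimidazole to the known 4-methoxy-6-(2-oxopropyl)-2H-pyran-2-one F4. Dilithiated 1 is mono-alkylated with 1,9-dibromononane (3 equiv, THF/DMPU) to (S)-14-bromotetradec-4-yn-2-ol F5. The dianion of F4 (LiN(iPr)2, 2.2 equiv, THF/HMPA, −78 → 0 °C) is then alkylated at its terminal methyl carbon by the lithium alkoxide of F5, which gives 6, where the fallback comes back to the route.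

## Further compounds

F1 | step 5 | (R)-7-methoxy-3-[(S)-10-oxo-13-(trimethylsilyloxy)tetradecyl]-5-(trimethylsilyloxy)isobenzofuran-1(3H)-one | COc1cc(O[Si](C)(C)C)cc2c1C(=O)O[C@@H]2CCCCCCCCCC(=O)CC[C@H](C)O[Si](C)(C)C
F2 | step 5 | (R)-5-hydroxy-3-[(S)-13-hydroxy-10-oxotetradecyl]-7-methoxyisobenzofuran-1(3H)-one | COc1cc(O)cc2c1C(=O)O[C@@H]2CCCCCCCCCC(=O)CC[C@H](C)O
F3 | step 3 | methyl 4-hydroxy-6-[(S)-14-hydroxypentadec-11-yn-1-yl]-2-methoxybenzoate | COC(=O)c1c(OC)cc(O)cc1CCCCCCCCCCC#CC[C@H](C)O
F4 | step 2 | 4-methoxy-6-(2-oxopropyl)-2H-pyran-2-one | COC1=CC(=O)OC(CC(C)=O)=C1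
F5 | step 2 | (S)-14-bromotetradec-4-yn-2-ol | BrCCCCCCCCCC#CC[C@H](C)O
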